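All runs are simulated with made-up constants; scatter was added.

| flask | solid substrate | temperature | remark | time |
|---|---|---|---|---|
| blue | 1.4 M | 20 °C | the very flask that is asked about, followed so far |  |
| violet | 2.1 M | 26 °C | run made earlier |  |
| flask | 1.4 M | 20 °C |  | 8.0 d |

| run | time / h | target / % | solid substrate / % |
|---|---|---|---|
| blue | 30.0 | 3.7 | 53.2 |
| blue | 60.0 | 12.7 | 21.9 |
| blue | 96.0 | 19.0 | 0 |
| blue | 120 | 20.7 | 0.3 |
| violet | 4.00 | 0.2 | 95.3 |
| violet | 10.0 | 0.5 | 87.3 |
| violet | 20.0 | 1.8 | 76.9 |
| violet | 30.0 | 3.5 | 67.6 |

(each reading ± 0.5 percentage points)

- solid, in amounts per volume of the solution: solid substrate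
- what is taken out of target is counted as made
- the analysis behind the earlier runs scatters by 0.5 percentage points, standard deviation
- at the start none of the solid substrate is in solution

- Tuesday's: change nothing and wait 4.0 d more
- Saturday's: at 8.0 d take out 90 % of the target then present, then wait 4.0 d
- Wednesday's: at 8.0 d raise the temperature by 15 K, then wait 4.0 d

1. target, in percent of the solid substrate first charged, at 8.0 d
2. the option that brings most further target ("none" if no option brings more than 2 percentage points) (Tuesday's / Saturday's / Wednesday's / none)
3. target present, with what was taken out counted in, in percent of the solid substrate first charged, after Tuesday's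
4. target present, with what was taken out counted in, in percent of the solid substrate first charged, after Wednesday's

- The pitfall with a solid is to read its fall as first order, where a rate constant removes the same fraction per hour whatever the charge.
- The readings refuse this: at 30.0 h the blue run had lost 46.8 % of its charge, while the violet run, though hotter, had lost 32.4 % of a larger charge at 30.0 h, a smaller fraction.
- In molar units the two runs nearly agree. I call the feed the charge times the fraction lost, divided by the time: blue gave 0.0218 M/h and violet 0.0227 M/h. So I read the dissolving as zero order in the solid, a reading from two runs that differ in temperature as well as in charge.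
- Zero order in the solid did not mean a steady rate. At the feed, the blue charge lasts 64.1 h, yet blue still held 21.9 % at 60.0 h, and its loss between its first two readings was 0.0146 M/h, less than the feed. With solid still present, I took the concentration setting the rate to be that of the dissolved material, which I expected to rise as the solid went.
- Once the solid read 0 % at 96.0 h, target gained 1.7 percentage points by 120 h. So I put target at 8.0 d near the last reading, 20.7 %, and expected little from waiting.
- The forecast stood higher than my figure, with 22.8 % now, 23.2 % after Tuesday's, 24 % after Wednesday's and Saturday's as best, holding that “Removing target should bring the most if the stall is reversible”.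
- The flask gave 20.9 % at 8.0 d, 19.2 % after Tuesday's and 6.01 % after Wednesday's. The best option was Saturday's, which brought 10 points further target.

    intermediate ⇌ target (K = 2.40, k = 0.00100 /min, Ea = 90.0 kJ/mol, ΔH = −41.0 kJ/mol)
    solid substrate ⇌ starting material, rate k2*(cs2 - [starting material]) while solid is left; crystals form when [starting material] > cs2 (solubility = 0.930 M, k = 5.40 × 10⁻⁴ /min)
    starting material ⇌ intermediate (K = 0.320, k = 5.40 × 10⁻⁴ /min, Ea = 103 kJ/mol, ΔH = −39.0 kJ/mol)
    starting material ⇌ dormant form (K = 2.20, k = 2.30 × 10⁻⁴ /min, Ea = 94.0 kJ/mol, ΔH = −27.0 kJ/mol)
    (constants at 20 °C)

- At 19.2 h the flask held 23.6 % starting material, so the scheme's dissolving rate was 0.0194 M/h, below my feed, an average up to 30.0 h that took in the start, when the scheme's rate was 0.0301 M/h. In the same flask, with each step taken net, intermediate was made 1.56 times as fast as it was used up at 33.0 h, but 0.717 times as fast at 192 h.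
- In the repeat at −5 °C, the feed, taken over unchanged as an estimate, has the charge last the same 64.1 h, shorter than 192 h. The computed repeat, however, still holds 25.3 % solid substrate beside 64.4 % starting material, so the scheme's dissolving rate is down to 9.28 × 10⁻⁴ M/h, and target stands at 0.921 %.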